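## Retrosynthetic overview

1. Target 13 ← hexabenzyl ether 12 by hydrogenolysis; all six phenols stay benzylated until the end.
2. 12 ← open-chain chalcone–diketone 10: the flavanone ring C (with C2) and the flavone ring E are closed together in one flask, by a catalytic asymmetric oxa-Michael addition followed by acid cyclodehydration.
3. 10 ← biaryl aldehyde 9 + acetophenone 2 (Claisen–Schmidt); 9 ← aryl iodide 5 + aryl bromide 7 (borylation and Suzuki coupling in one pot), so the biaryl bond exists before either heterocycle.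
4. 5 ← iodoacetophenone 3 + ester 4 (Claisen condensation); 3 ← 2 ← phloroacetophenone 1; compound 2 is used twice (rings A and D).
5. Ring order: the benzene rings A, B, D and F are bought (A/B = flavanone half, D/F = flavone half); rings C and E are formed last, in the same operation.

For the thiourea of step 7, the pseudoenantiomer (quinine- or quinidine-derived) that closes ring C to the 2S product is assigned by a test run.

Note on drawing: the 1,3-diketones 5, 9, 10 and 11 are drawn in the open diketo form; each equilibrates with its enol and its cyclic hemiketal, and none is dehydrated before step 7.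

## Route

Step 1
Reactants: 1 2′,4′,6′-trihydroxyacetophenone
Product: 2 1-[2,4-bis(benzyloxy)-6-hydroxyphenyl]ethan-1-one
Conditions: BnBr (2.1 equiv), K2CO3 (2.2 equiv), DMF, 0 °C → rt
Reagents that add atoms: benzyl bromide, BrCc1ccccc1
Why: Williamson ether synthesis in which the para OH and one ortho OH are alkylated, while the other ortho OH is hydrogen-bonded to the acetyl carbonyl and stays free when only two equivalents of halide are used.

Step 2
Reactants: 2 1-[2,4-bis(benzyloxy)-6-hydroxyphenyl]ethan-1-one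
Product: 3 1-[4,6-bis(benzyloxy)-2-hydroxy-3-iodophenyl]ethan-1-one
Conditions: N-iodosuccinimide (1.0 equiv), DMF, 0 °C → rt, dark
Reagents that add atoms: N-iodosuccinimide, O=C1CCC(=O)N1I
Why: Electrophilic aromatic iodination goes to the carbon ortho to the free phenol, which is less hindered than the carbon between the two benzyloxy groups, and this places the halogen at the future C8 of the flavone.

Step 3
Reactants: 3 1-[4,6-bis(benzyloxy)-2-hydroxy-3-iodophenyl]ethan-1-one; 4 methyl 4-(benzyloxy)benzoate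
Product: 5 1-[4,6-bis(benzyloxy)-2-hydroxy-3-iodophenyl]-3-[4-(benzyloxy)phenyl]propane-1,3-dione
Conditions: LiN(SiMe3)2 (4 equiv), THF, −78 °C; then 4, −78 → 40 °C; cold 1 M HCl to pH 5
Reagents that add atoms: none
Why: Crossed Claisen condensation (a one-step equivalent of the Baker–Venkataraman sequence) in which the lithium phenoxide–enolate dianion of 3 is acylated on carbon by the non-enolisable ester 4, the product rests as its diketonate until the quench, and the aryl iodide and benzyl ethers are inert to the amide base.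

Step 4
Reactants: 6 3-bromo-4-hydroxybenzaldehyde
Product: 7 4-(benzyloxy)-3-bromobenzaldehyde
Conditions: BnBr (1.1 equiv), K2CO3, DMF, rt
Reagents that add atoms: benzyl bromide, BrCc1ccccc1
Why: Williamson ether synthesis on an acidic para-formyl phenol, with no competing site.

Step 5
Reactants: 7 4-(benzyloxy)-3-bromobenzaldehyde; 5 1-[4,6-bis(benzyloxy)-2-hydroxy-3-iodophenyl]-3-[4-(benzyloxy)phenyl]propane-1,3-dione
Product: 9 4-(benzyloxy)-3-{4,6-bis(benzyloxy)-3-[3-(4-benzyloxyphenyl)-3-oxopropanoyl]-2-hydroxyphenyl}benzaldehyde, via pinacol boronate 8 (not isolated)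
Conditions: B2pin2 (1.05 equiv), PdCl2(dppf) (3 mol %), KOAc, 1,4-dioxane, 90 °C; then 5 (0.85 equiv), Pd(OAc)2 (5 mol %), SPhos (10 mol %), aq. K3PO4, 80 °C
Reagents that add atoms: bis(pinacolato)diboron, CC1(C)OB(OC1(C)C)B1OC(C)(C)C(C)(C)O1 (its boron is kept in 8 only; nothing from it remains in 9)
Why: Miyaura borylation of the bromide followed in the same flask by Suzuki–Miyaura coupling, in which the iodide of 5 adds oxidatively to SPhos-ligated zerovalent palladium although it sits between two oxygen substituents, while the phenoxide and diketonate of 5 and the aldehyde of 8 are spectators in aqueous phosphate.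

Step 6
Reactants: 9 4-(benzyloxy)-3-{4,6-bis(benzyloxy)-3-[3-(4-benzyloxyphenyl)-3-oxopropanoyl]-2-hydroxyphenyl}benzaldehyde; 2 1-[2,4-bis(benzyloxy)-6-hydroxyphenyl]ethan-1-one
Product: 10 (E)-1-[2,4-bis(benzyloxy)-6-hydroxyphenyl]-3-(4-(benzyloxy)-3-{4,6-bis(benzyloxy)-3-[3-(4-benzyloxyphenyl)-3-oxopropanoyl]-2-hydroxyphenyl}phenyl)prop-2-en-1-one
Conditions: 2 (1.2 equiv), KOH (50 % aq.), EtOH–THF, 0 °C → rt; cold aq. AcOH to pH 5
Reagents that add atoms: none
Why: Claisen–Schmidt condensation in which 2 is the only partner with a free enolisable methyl ketone (the diketone of 9 rests as its stabilised enolate, whose aldol adducts revert) and 9 is the only aldehyde, E1cB loss of water gives the E-enone, and in strong base the product stays open as its phenoxide so that no flavanone forms before step 7.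

Step 7
Reactants: 10 (E)-1-[2,4-bis(benzyloxy)-6-hydroxyphenyl]-3-(4-(benzyloxy)-3-{4,6-bis(benzyloxy)-3-[3-(4-benzyloxyphenyl)-3-oxopropanoyl]-2-hydroxyphenyl}phenyl)prop-2-en-1-one
Product: 12 (2S)-5,7-bis(benzyloxy)-2-{4-(benzyloxy)-3-[5,7-bis(benzyloxy)-2-(4-benzyloxyphenyl)-4-oxo-4H-chromen-8-yl]phenyl}chroman-4-one, via flavanone diketone 11 (not isolated)
Conditions: N-[3,5-bis(trifluoromethyl)phenyl]-N′-(6′-methoxycinchonan-9-yl)thiourea (20 mol %; 9-epi-quinine or 9-epi-quinidine series, pseudoenantiomer giving the 2S flavanone), toluene (0.02 M), rt, until < 2 % of 10 remains (HPLC); then TsOH·H2O (0.6 equiv), 70 °C; 12 recrystallised from EtOAc–heptane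
Reagents that add atoms: none
Why: Proposed new method: the quinuclidine nitrogen of the bifunctional catalyst deprotonates the free ortho OH of ring A while the thiourea hydrogen-bonds the enone carbonyl, so the 6-endo-trig oxa-Michael closure of ring C occurs on one enone face and sets C2 as S under kinetic control (the ortho benzyloxy group twists the chalcone and makes closure strongly downhill, so reversal is slow), after which TsOH in the same flask quenches the amine and cyclodehydrates the 2-hydroxyaryl 1,3-diketone through its only free phenol to give ring E with the biaryl at C8, the closest known chemistry being the cinchona-thiourea oxa-Michael cyclisation of activated 2-hydroxyphenyl alkylidene ketoesters followed by TsOH in one pot without loss of ee and the acid cyclodehydration of 2-hydroxydibenzoylmethanes to flavones.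

Step 8
Reactants: 12 (2S)-5,7-bis(benzyloxy)-2-{4-(benzyloxy)-3-[5,7-bis(benzyloxy)-2-(4-benzyloxyphenyl)-4-oxo-4H-chromen-8-yl]phenyl}chroman-4-one
Product: 13 (2S)-5,7-dihydroxy-2-{4-hydroxy-3-[5,7-dihydroxy-2-(4-hydroxyphenyl)-4-oxo-4H-chromen-8-yl]phenyl}chroman-4-one
Conditions: H2 (1 atm), Pd/C (10 % Pd), THF–MeOH, rt, stopped at full debenzylation
Reagents that add atoms: none
Why: Catalytic hydrogenolysis cleaves the six benzyl aryl ethers much faster than it attacks the cyclic C2–O bond, the flavone C2=C3 bond or the aryl ketones at 1 atm and room temperature, and the neutral medium leaves the C2 stereocentre untouched.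

## Compound list

1 | 2′,4′,6′-trihydroxyacetophenone (phloroacetophenone) | CC(=O)c1c(O)cc(O)cc1O | starting material
2 | 1-[2,4-bis(benzyloxy)-6-hydroxyphenyl]ethan-1-one | CC(=O)c1c(O)cc(OCc2ccccc2)cc1OCc1ccccc1 | intermediate
3 | 1-[4,6-bis(benzyloxy)-2-hydroxy-3-iodophenyl]ethan-1-one | CC(=O)c1c(O)c(I)c(OCc2ccccc2)cc1OCc1ccccc1 | intermediate
4 | methyl 4-(benzyloxy)benzoate | COC(=O)c1ccc(OCc2ccccc2)cc1 | starting material
5 | 1-[4,6-bis(benzyloxy)-2-hydroxy-3-iodophenyl]-3-[4-(benzyloxy)phenyl]propane-1,3-dione | O=C(CC(=O)c1ccc(OCc2ccccc2)cc1)c1c(O)c(I)c(OCc2ccccc2)cc1OCc1ccccc1 | intermediate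
6 | 3-bromo-4-hydroxybenzaldehyde | O=Cc1ccc(O)c(Br)c1 | starting material
7 | 4-(benzyloxy)-3-bromobenzaldehyde | O=Cc1ccc(OCc2ccccc2)c(Br)c1 | intermediate
8 | 4-(benzyloxy)-3-(4,4,5,5-tetramethyl-1,3,2-dioxaborolan-2-yl)benzaldehyde | O=Cc1ccc(OCc2ccccc2)c(B2OC(C)(C)C(C)(C)O2)c1 | intermediate
9 | 4-(benzyloxy)-3-{4,6-bis(benzyloxy)-3-[3-(4-benzyloxyphenyl)-3-oxopropanoyl]-2-hydroxyphenyl}benzaldehyde | O=Cc1ccc(OCc2ccccc2)c(-c2c(O)c(C(=O)CC(=O)c3ccc(OCc4ccccc4)cc3)c(OCc3ccccc3)cc2OCc2ccccc2)c1 | intermediate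
10 | (E)-1-[2,4-bis(benzyloxy)-6-hydroxyphenyl]-3-(4-(benzyloxy)-3-{4,6-bis(benzyloxy)-3-[3-(4-benzyloxyphenyl)-3-oxopropanoyl]-2-hydroxyphenyl}phenyl)prop-2-en-1-one | O=C(/C=C/c1ccc(OCc2ccccc2)c(-c2c(O)c(C(=O)CC(=O)c3ccc(OCc4ccccc4)cc3)c(OCc3ccccc3)cc2OCc2ccccc2)c1)c1c(O)cc(OCc2ccccc2)cc1OCc1ccccc1 | intermediate
11 | (2S)-5,7-bis(benzyloxy)-2-(4-(benzyloxy)-3-{4,6-bis(benzyloxy)-3-[3-(4-benzyloxyphenyl)-3-oxopropanoyl]-2-hydroxyphenyl}phenyl)chroman-4-one | O=C1C[C@@H](c2ccc(OCc3ccccc3)c(-c3c(O)c(C(=O)CC(=O)c4ccc(OCc5ccccc5)cc4)c(OCc4ccccc4)cc3OCc3ccccc3)c2)Oc2cc(OCc3ccccc3)cc(OCc3ccccc3)c21 | intermediate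
12 | (2S)-5,7-bis(benzyloxy)-2-{4-(benzyloxy)-3-[5,7-bis(benzyloxy)-2-(4-benzyloxyphenyl)-4-oxo-4H-chromen-8-yl]phenyl}chroman-4-one | O=C1C[C@@H](c2ccc(OCc3ccccc3)c(-c3c(OCc4ccccc4)cc(OCc4ccccc4)c4c(=O)cc(-c5ccc(OCc6ccccc6)cc5)oc34)c2)Oc2cc(OCc3ccccc3)cc(OCc3ccccc3)c21 | intermediate
13 | (2S)-5,7-dihydroxy-2-{4-hydroxy-3-[5,7-dihydroxy-2-(4-hydroxyphenyl)-4-oxo-4H-chromen-8-yl]phenyl}chroman-4-one ((2S)-2,3-dihydroamentoflavone) | O=C1C[C@@H](c2ccc(O)c(-c3c(O)cc(O)c4c(=O)cc(-c5ccc(O)cc5)oc34)c2)Oc2cc(O)cc(O)c21 | target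

## Step count

Total steps: 8.
Longest linear sequence: 7 steps (1 → 2 → 3 → 5 → 9 → 10 → 12 → 13; steps 1, 2, 3, 5, 6, 7, 8). Step 4 lies on the side branch 6 → 7.

## The three steps most likely to fail

**Step 7.** The oxa-Michael addition onto a chalcone with no activating group may give insufficient ee. Any chalcone still present when the acid is added closes without stereocontrol. Fallback by resolution instead of asymmetric catalysis: setting out from 10, both rings are closed without stereocontrol (NaOAc, EtOH–THF, reflux; then TsOH·H2O, toluene, 70 °C) to give the racemic hexabenzyl ether F1. Preparative chromatography on an amylose-based chiral stationary phase (supercritical CO2–MeOH) separates F1 into 12, where the route is rejoined, and the (2R)-hexabenzyl ether F2. F2 is returned to F1 by base-induced ring opening and reclosure (NaOAc, EtOH–THF, reflux) and resolved again.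

**Step 5.** The coupling is hindered, follows an in-flask borylation, and is run on an iodide that carries a free, metal-binding 1,3-diketone. Fallback that makes the biaryl before the diketone: setting out from 7 and 3, boronate 8 is made and isolated (B2pin2, PdCl2(dppf), KOAc, dioxane, 90 °C) and coupled with iodoacetophenone 3 (Pd(OAc)2, SPhos, aq. K3PO4, toluene, 80 °C) to give the biaryl keto-aldehyde F3. The aldehyde is masked with HC(OMe)3 and catalytic TsOH in MeOH at rt to give the dimethyl acetal F4. Claisen condensation of F4 with ester 4 (LiN(SiMe3)2, THF) gives the diketone acetal F5. Brief treatment of F5 with dilute HCl in THF at rt frees the aldehyde and gives 9, where the route is rejoined.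

**Step 6.** The aldol condensation runs in the presence of an unprotected 1,3-diketone, which may condense with the aldehyde or be cleaved by hydroxide. Fallback that reverses the order of bond formation: setting out from 7 and 2, the enone is made first on the simple aldehyde (KOH, EtOH–THF, rt) to give the bromochalcone F6. Miyaura borylation (B2pin2, PdCl2(dppf), KOAc, dioxane, 80 °C) gives the chalcone pinacol boronate F7. F7 is coupled with iodo-diketone 5 (Pd(OAc)2, SPhos, aq. K3PO4, dioxane, 70 °C; the chalcone is held open as its phenoxide in this medium) to give 10 directly, where the route is rejoined.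

## Further compounds

F1 | step 7 | rac-5,7-bis(benzyloxy)-2-{4-(benzyloxy)-3-[5,7-bis(benzyloxy)-2-(4-benzyloxyphenyl)-4-oxo-4H-chromen-8-yl]phenyl}chroman-4-one | O=C1CC(c2ccc(OCc3ccccc3)c(-c3c(OCc4ccccc4)cc(OCc4ccccc4)c4c(=O)cc(-c5ccc(OCc6ccccc6)cc5)oc34)c2)Oc2cc(OCc3ccccc3)cc(OCc3ccccc3)c21
F2 | step 7 | (2R)-5,7-bis(benzyloxy)-2-{4-(benzyloxy)-3-[5,7-bis(benzyloxy)-2-(4-benzyloxyphenyl)-4-oxo-4H-chromen-8-yl]phenyl}chroman-4-one | O=C1C[C@H](c2ccc(OCc3ccccc3)c(-c3c(OCc4ccccc4)cc(OCc4ccccc4)c4c(=O)cc(-c5ccc(OCc6ccccc6)cc5)oc34)c2)Oc2cc(OCc3ccccc3)cc(OCc3ccccc3)c21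
F3 | step 5 | 3-[3-acetyl-4,6-bis(benzyloxy)-2-hydroxyphenyl]-4-(benzyloxy)benzaldehyde | CC(=O)c1c(O)c(-c2cc(C=O)ccc2OCc2ccccc2)c(OCc2ccccc2)cc1OCc1ccccc1
F4 | step 5 | 1-{4,6-bis(benzyloxy)-3-[2-(benzyloxy)-5-(dimethoxymethyl)phenyl]-2-hydroxyphenyl}ethan-1-one | CC(=O)c1c(O)c(-c2cc(C(OC)OC)ccc2OCc2ccccc2)c(OCc2ccccc2)cc1OCc1ccccc1
F5 | step 5 | 1-{4,6-bis(benzyloxy)-3-[2-(benzyloxy)-5-(dimethoxymethyl)phenyl]-2-hydroxyphenyl}-3-[4-(benzyloxy)phenyl]propane-1,3-dione | COC(OC)c1ccc(OCc2ccccc2)c(-c2c(O)c(C(=O)CC(=O)c3ccc(OCc4ccccc4)cc3)c(OCc3ccccc3)cc2OCc2ccccc2)c1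
F6 | step 6 | (E)-1-[2,4-bis(benzyloxy)-6-hydroxyphenyl]-3-[4-(benzyloxy)-3-bromophenyl]prop-2-en-1-one | O=C(/C=C/c1ccc(OCc2ccccc2)c(Br)c1)c1c(O)cc(OCc2ccccc2)cc1OCc1ccccc1
F7 | step 6 | (E)-1-[2,4-bis(benzyloxy)-6-hydroxyphenyl]-3-[4-(benzyloxy)-3-(4,4,5,5-tetramethyl-1,3,2-dioxaborolan-2-yl)phenyl]prop-2-en-1-one | O=C(/C=C/c1ccc(OCc2ccccc2)c(B2OC(C)(C)C(C)(C)O2)c1)c1c(O)cc(OCc2ccccc2)cc1OCc1ccccc1
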